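**Retrosynthetic overview**

1. Target 22 ⇐ Schenck ene reaction (oxygen to C7, new C11=C12) of enone diester 21 ⇐ acylation of the 3α,4α-diol ⇐ cis-dihydroxylation of the C3=C4 bond.
2. The C7=C11 isopropylidene ketone ⇐ aldol condensation of acetone at C7 of the trans-octalone 11.
3. Ring A ⇐ ring-closing metathesis forming C3=C4 from a C10 butenyl arm and a C5 isopropenyl arm; quaternary C10 ⇐ conjugate addition to enone 7, anti to the C5 substituent.
4. Ring B (C5–C6–C7–C8–C9–C10) ⇐ one-carbon enlargement of a cyclopentane (C5, C6, C7, C8, C10). The enabling feature is that C9 is a bare CH2 between the C8 carbonyl and the methyl-bearing C10: the C8(=O)–C9H2–C10(CH3) unit is the retron of a methylene inserted into a C8=C10 enol ether.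
5. Cyclopentane ⇐ asymmetric conjugate addition of isopropenyl to 2-methylcyclopent-2-en-1-one (sets C5). Ring order: five-membered ring → ring B (by enlargement) → ring A (by metathesis).

Key step: step 3

Assumption: eudesmane numbering is used (decalin C1–C10, three-carbon unit C11–C13 on C7, C14 on C10, C15 on C4); the target is read as 3R,4S,5R,7S,10R, i.e. trans-fused with 10β-methyl, 5α-H, 3α-angeloyloxy, 4α-acetoxy, 7α-hydroperoxy.

**Route**

Step 1
Reactants: 1 2-methylcyclopent-2-en-1-one; 2 prop-1-en-2-ylmagnesium bromide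
Product: 4 (S)-trimethyl{[2-methyl-3-(prop-1-en-2-yl)cyclopent-1-en-1-yl]oxy}silane, via bromomagnesium enolate 3 (not isolated)
Conditions: Cu(OTf)2 (3 mol %), chiral imidazolinium salt as carbene precursor (4 mol %, antipode giving the 3S adduct), Et2O, -10 °C; then TMSCl, Et3N, DMPU, -78 → 0 °C
Reagents that add atoms: chlorotrimethylsilane C[Si](C)(C)Cl
Why: Copper–carbene-catalysed asymmetric conjugate addition of a Grignard reagent to an α-substituted cyclic enone, in which the chiral ligand selects the enone face and so sets C5, followed by O-silylation of the regiodefined magnesium enolate, which fixes the enol double bond between C8 and C10.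

Step 2
Reactants: 4 (S)-trimethyl{[2-methyl-3-(prop-1-en-2-yl)cyclopent-1-en-1-yl]oxy}silane
Product: 5 (1R,4S,5S)-trimethyl{[5-methyl-4-(prop-1-en-2-yl)bicyclo[3.1.0]hexan-1-yl]oxy}silane
Conditions: Et2Zn (1.5 equiv), CH2I2 (1.5 equiv), CH2Cl2, 0 °C
Reagents that add atoms: diiodomethane ICI
Why: Simmons–Smith cyclopropanation with the Et2Zn/CH2I2 carbenoid should select the electron-rich tetrasubstituted silyl enol ether over the isopropenyl group and deliver the methylene (the future C9) anti to the C5 substituent; the two cyclopropane stereocentres are only transient and are erased in step 3.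

Step 3
Reactants: 5 (1R,4S,5S)-trimethyl{[5-methyl-4-(prop-1-en-2-yl)bicyclo[3.1.0]hexan-1-yl]oxy}silane
Product: 7 (S)-3-methyl-4-(prop-1-en-2-yl)cyclohex-2-en-1-one, via β-chloro ketone 6 (not isolated)
Conditions: FeCl3 (2.2 equiv), DMF, 0 °C; then NaOAc, MeOH, 40 °C
Reagents that add atoms: none
Why: Single-electron oxidation of the siloxycyclopropane by FeCl3 (trivalent iron) releases the silyl group and gives a cyclopropyloxy radical that cleaves the shared C8–C10 bond, forming the C8 carbonyl and the tertiary C10 radical, which takes chlorine from a second FeCl3 to give 6; acetate then removes HCl across C9–C10 by an E1cB pathway. The closest known reaction type is the Ito–Saegusa ring enlargement of 1-siloxybicyclo[n.1.0]alkanes to cycloalk-2-enones. Ring B is not closed by bond formation: it arises by one-carbon enlargement, the zero-atom bridge of the bicyclo[3.1.0]hexane being cut so that C9 becomes a ring member between C8 and C10. No stereocentre is created; the two cyclopropane centres are erased and C5, which is not part of the reacting bonds, is retained. The step needs endocyclic rather than exocyclic (C8–C9) cyclopropane scission, secured by formation of a tertiary instead of a primary radical, and elimination only toward C9, the sole carbon that is α to the carbonyl. Integrity of the allylic, γ-positioned C5 centre rests on the mild acetate base and moderate temperature, which should not remove the γ-proton.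

Step 4
Reactants: 7 (S)-3-methyl-4-(prop-1-en-2-yl)cyclohex-2-en-1-one; 8 but-3-en-1-ylmagnesium bromide
Product: 10 (3R,4S)-3-(but-3-en-1-yl)-3-methyl-4-(prop-1-en-2-yl)cyclohexan-1-one, via silyl enol ether 9 (not isolated)
Conditions: CuBr·SMe2 (10 mol %), TMSCl, THF, -78 → -30 °C; then 1 M HCl, 0 °C
Reagents that add atoms: none
Why: Copper-catalysed, TMSCl-accelerated conjugate addition of a Grignard reagent to the β,β-disubstituted enone, in which the C5 isopropenyl group sits pseudoaxial to avoid allylic strain with the C10 methyl group and the nucleophile enters on the opposite face, sets the quaternary centre C10 with the butenyl chain trans to the isopropenyl group; dilute acid then cleaves the silyl enol ether 9.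

Step 5
Reactants: 10 (3R,4S)-3-(but-3-en-1-yl)-3-methyl-4-(prop-1-en-2-yl)cyclohexan-1-one
Product: 11 (4aR,8aR)-5,8a-dimethyl-3,4,4a,7,8,8a-hexahydronaphthalen-2(1H)-one
Conditions: second-generation Grubbs catalyst RuCl2(=CHPh)(PCy3)(H2IMes) (3 mol %), CH2Cl2, 40 °C
Reagents that add atoms: none
Why: Ring-closing metathesis of the monosubstituted and the 1,1-disubstituted alkene closes ring A as a cyclohexene with the trisubstituted C3=C4 bond, driven by loss of ethene; the trans disposition of the two alkenyl arms makes the ring fusion trans and no new stereocentre is formed.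

Step 6
Reactants: 11 (4aR,8aR)-5,8a-dimethyl-3,4,4a,7,8,8a-hexahydronaphthalen-2(1H)-one; 12 acetone
Product: 14 (5R,7R,10R)-11-hydroxyeudesm-3-en-8-one, via lithium enolate 13 (not isolated)
Conditions: LDA (1.1 equiv), THF, -78 °C; acetone, -78 °C; aq NH4Cl
Reagents that add atoms: none
Why: Kinetic deprotonation with LDA should occur at C7 because C9 is shielded by the quaternary C10, and the lithium enolate adds to acetone in an aldol reaction; the new C7 centre (side chain expected equatorial) is removed again in step 7.

Step 7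
Reactants: 14 (5R,7R,10R)-11-hydroxyeudesm-3-en-8-one
Product: 16 (5R,10R)-eudesma-3,7(11)-dien-8-one, via tertiary methanesulfonate 15 (not isolated)
Conditions: MsCl, Et3N, CH2Cl2, 0 °C; then DBU, 25 °C
Reagents that add atoms: none
Why: Mesylation of the tertiary alcohol and base-induced E1cB elimination through the C7 enolate complete the aldol condensation to the conjugated isopropylidene ketone, DBU bringing any β,γ-isomer into conjugation.

Step 8
Reactants: 16 (5R,10R)-eudesma-3,7(11)-dien-8-one
Product: 17 (3R,4S,5R,10R)-3,4-dihydroxyeudesm-7(11)-en-8-one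
Conditions: OsO4 (2 mol %), NMO (1.3 equiv), acetone/H2O, 0 → 20 °C
Reagents that add atoms: osmium tetroxide O=[Os](=O)(=O)=O; 4-methylmorpholine 4-oxide C[N+]1([O-])CCOCC1 (replenishes the transferred oxygen)
Why: Catalytic OsO4 cis-dihydroxylation with NMO as reoxidant should attack the electron-rich trisubstituted C3=C4 bond in preference to the electron-poor tetrasubstituted enone, from the α-face opposite the axial C10 methyl group, which sets C3 and C4 as the 3α,4α-diol.

Step 9
Reactants: 17 (3R,4S,5R,10R)-3,4-dihydroxyeudesm-7(11)-en-8-one; 18 angelic acid [(Z)-2-methylbut-2-enoic acid]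
Product: 20 (3R,4S,5R,10R)-4-hydroxy-8-oxoeudesm-7(11)-en-3-yl (Z)-2-methylbut-2-enoate, via mixed anhydride 19 (not isolated)
Conditions: 18, 2,4,6-trichlorobenzoyl chloride, Et3N, toluene, 20 °C; then 17, toluene, 80 °C
Reagents that add atoms: none
Why: Yamaguchi esterification through the mixed anhydride 19 should acylate the secondary 3α-hydroxyl selectively over the tertiary 4α-hydroxyl, and the absence of a nucleophilic catalyst and of strong base should preserve the Z geometry of the angelate; no stereocentre is touched.

Step 10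
Reactants: 20 (3R,4S,5R,10R)-4-hydroxy-8-oxoeudesm-7(11)-en-3-yl (Z)-2-methylbut-2-enoate
Product: 21 (3R,4S,5R,10R)-4-acetoxy-8-oxoeudesm-7(11)-en-3-yl (Z)-2-methylbut-2-enoate
Conditions: Ac2O, Sc(OTf)3 (2 mol %), MeCN, -20 °C
Reagents that add atoms: acetic anhydride CC(=O)OC(C)=O
Why: Lewis-acid-catalysed acetylation at low temperature acylates the hindered tertiary alcohol on oxygen, so C4 keeps its configuration, and should avoid elimination.

Step 11
Reactants: 21 (3R,4S,5R,10R)-4-acetoxy-8-oxoeudesm-7(11)-en-3-yl (Z)-2-methylbut-2-enoate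
Product: 22 (3R,4S,5R,7S,10R)-4-acetoxy-7-hydroperoxy-8-oxoeudesm-11-en-3-yl (Z)-2-methylbut-2-enoate (CNP0360871.1)
Conditions: O2, tetraphenylporphyrin (1 mol %), visible light (>500 nm), CH2Cl2, -20 °C
Reagents that add atoms: dioxygen O=O
Why: Schenck ene reaction of singlet oxygen with the s-cis enone: oxygen bonds to C7 while a hydrogen of a C11 methyl group is transferred and the double bond moves to C11=C12, oxygen being expected to arrive axially on the α-face of C7 so that the isopropenyl group ends equatorial; the electron-poor trisubstituted angelate should react far more slowly and the low-energy sensitiser cannot isomerise it.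

**Compound list**

1 | 2-methylcyclopent-2-en-1-one | CC1=CCCC1=O | starting material
2 | prop-1-en-2-ylmagnesium bromide | CC(=C)[Mg]Br | starting material
3 | bromomagnesium (S)-2-methyl-3-(prop-1-en-2-yl)cyclopent-1-en-1-olate | C1C[C@@H](C(C)=C)C(C)=C1O[Mg]Br | intermediate
4 | (S)-trimethyl{[2-methyl-3-(prop-1-en-2-yl)cyclopent-1-en-1-yl]oxy}silane | C1C[C@@H](C(C)=C)C(C)=C1O[Si](C)(C)C | intermediate
5 | (1R,4S,5S)-trimethyl{[5-methyl-4-(prop-1-en-2-yl)bicyclo[3.1.0]hexan-1-yl]oxy}silane (cyclopropane CH2 anti to isopropenyl) | C1C[C@@H](C(C)=C)[C@]2(C)C[C@]12O[Si](C)(C)C | intermediate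
6 | (4S)-3-chloro-3-methyl-4-(prop-1-en-2-yl)cyclohexan-1-one (epimers at the chlorine-bearing carbon) | C1C[C@@H](C(C)=C)C(C)(Cl)CC1=O | intermediate
7 | (S)-3-methyl-4-(prop-1-en-2-yl)cyclohex-2-en-1-one | C1C[C@@H](C(C)=C)C(C)=CC1=O | intermediate
8 | but-3-en-1-ylmagnesium bromide | C=CCC[Mg]Br | starting material
9 | trimethylsilyl enol ether of 10 (enol double bond toward the CH2 next to the quaternary carbon, ring configuration as in 10) | C1C[C@@H](C(C)=C)[C@](C)(CCC=C)C=C1O[Si](C)(C)C | intermediate
10 | (3R,4S)-3-(but-3-en-1-yl)-3-methyl-4-(prop-1-en-2-yl)cyclohexan-1-one (butenyl trans to isopropenyl) | C1C[C@@H](C(C)=C)[C@](C)(CCC=C)CC1=O | intermediate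
11 | (4aR,8aR)-5,8a-dimethyl-3,4,4a,7,8,8a-hexahydronaphthalen-2(1H)-one [(5R,10R)-15-... eudesmane skeleton without C11–C13: trans-fused, C3=C4, 8-ketone] | C1C[C@@H]2[C@](C)(CCC=C2C)CC1=O | intermediate
12 | acetone | CC(C)=O | starting material
13 | lithium enolate of 11 (C7=C8 enolate) | C=1C[C@@H]2[C@](C)(CCC=C2C)CC=1O[Li] | intermediate
14 | (5R,7R,10R)-11-hydroxyeudesm-3-en-8-one (side chain 7β, equatorial) | CC(C)(O)[C@H]1C[C@@H]2[C@](C)(CCC=C2C)CC1=O | intermediate
15 | (5R,7R,10R)-8-oxoeudesm-3-en-11-yl methanesulfonate | CC(C)(OS(C)(=O)=O)[C@H]1C[C@@H]2[C@](C)(CCC=C2C)CC1=O | intermediate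
16 | (5R,10R)-eudesma-3,7(11)-dien-8-one | CC(C)=C1C[C@@H]2[C@](C)(CCC=C2C)CC1=O | intermediate
17 | (3R,4S,5R,10R)-3,4-dihydroxyeudesm-7(11)-en-8-one (3α,4α-diol) | CC(C)=C1C[C@@H]2[C@](C)(CC[C@@H](O)[C@@]2(C)O)CC1=O | intermediate
18 | angelic acid, (Z)-2-methylbut-2-enoic acid | C/C=C(/C)C(=O)O | starting material
19 | (Z)-2-methylbut-2-enoic 2,4,6-trichlorobenzoic anhydride | C/C=C(/C)C(=O)OC(=O)c1c(Cl)cc(Cl)cc1Cl | intermediate
20 | (3R,4S,5R,10R)-4-hydroxy-8-oxoeudesm-7(11)-en-3-yl (Z)-2-methylbut-2-enoate | CC(C)=C1C[C@@H]2[C@](C)(CC[C@@H](OC(=O)/C(C)=C\C)[C@@]2(C)O)CC1=O | intermediate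
21 | (3R,4S,5R,10R)-4-acetoxy-8-oxoeudesm-7(11)-en-3-yl (Z)-2-methylbut-2-enoate | CC(C)=C1C[C@@H]2[C@](C)(CC[C@@H](OC(=O)/C(C)=C\C)[C@@]2(C)OC(C)=O)CC1=O | intermediate
22 | (3R,4S,5R,7S,10R)-4-acetoxy-7-hydroperoxy-8-oxoeudesm-11-en-3-yl (Z)-2-methylbut-2-enoate | C=C(C)[C@@]1(OO)C[C@@H]2[C@](C)(CC[C@@H](OC(=O)/C(C)=C\C)[C@@]2(C)OC(C)=O)CC1=O | target

**Summary**

Total step count: 11. Longest linear sequence: 11 steps (1 → 22).

Steps most likely to fail:

Step 11. What may go wrong: hydrogen abstraction from C6 instead of the C11 methyl groups (giving the conjugated 11-hydroperoxide), oxygen delivery to the β-face of C7, or competing ene oxidation of the angelate. Fallback, setting out from 21 and returning at 22: the oxygen is introduced ionically instead of by a pericyclic route. KHMDS (1.05 equiv, THF, -78 °C) should remove a proton from a C11 methyl group, since the α′-position C9 is shielded by the quaternary C10, to give the potassium dienolate of 21 F6. Dry O2 at -78 °C should then react at the α-carbon C7 from the axial α-face, and an acetic acid quench at -78 °C should release 22; this is the known low-temperature oxygenation of enolates to α-hydroperoxy carbonyl compounds.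

Step 1. What may go wrong: poor enantiofacial discrimination with an alkenyl Grignard reagent on the α-methyl enone, or erosion by an uncatalysed background addition. Fallback, setting out from 2 and returning at 4: a stoichiometric sulfoxide auxiliary replaces the catalyst. The enantiopure enone (S)-2-[(4-methylphenyl)sulfinyl]cyclopent-2-en-1-one F1 is precomplexed with ZnBr2 (THF, -78 °C) and treated with 2, addition occurring on the face of the zinc chelate away from the tolyl group. The resulting enolate is C-methylated in the same flask (MeI, DMPU) to give 2-methyl-2-[(4-methylphenyl)sulfinyl]-3-(prop-1-en-2-yl)cyclopentan-1-one F2. Aluminium amalgam (aqueous THF) removes the sulfinyl group to give (2S,3R)-2-methyl-3-(prop-1-en-2-yl)cyclopentan-1-one F3, and thermodynamic silylation (TMSCl, NaI, Et3N, MeCN) to the more substituted enol ether returns 4.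

Step 3. What may go wrong: migration of the isopropenyl double bond into conjugation or loss of configuration at C5 during the base-mediated dehydrochlorination, or exocyclic C8–C9 scission of the cyclopropane. Fallback, setting out from 4 and returning at 7, still a one-carbon enlargement of the cyclopentane: dibromocarbene (CHBr3, KOtBu, pentane, -20 °C) adds to the enol ether to give the dibromo(siloxy)cyclopropane F4. On warming (toluene, 80 °C) this opens by electrocyclic cleavage of the shared bond with loss of bromotrimethylsilane to (S)-2-bromo-3-methyl-4-(prop-1-en-2-yl)cyclohex-2-en-1-one F5. Neutral hydrodebromination with Bu3SnH and Pd(PPh3)4 (zerovalent palladium) in THF then returns 7.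

Further compounds

F1 | step 1 | (S)-2-[(4-methylphenyl)sulfinyl]cyclopent-2-en-1-one | Cc1ccc(cc1)[S@](=O)C1=CCCC1=O
F2 | step 1 | 2-methyl-2-[(4-methylphenyl)sulfinyl]-3-(prop-1-en-2-yl)cyclopentan-1-one (sulfur as in F1, C3 as in F3, C2 not assigned) | Cc1ccc(cc1)[S@](=O)C1(C)C(=O)CC[C@H]1C(C)=C
F3 | step 1 | (2S,3R)-2-methyl-3-(prop-1-en-2-yl)cyclopentan-1-one | C[C@@H]1C(=O)CC[C@H]1C(C)=C
F4 | step 3 | (4S)-{[6,6-dibromo-5-methyl-4-(prop-1-en-2-yl)bicyclo[3.1.0]hexan-1-yl]oxy}trimethylsilane | C1C[C@@H](C(C)=C)C2(C)C(Br)(Br)C12O[Si](C)(C)C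
F5 | step 3 | (S)-2-bromo-3-methyl-4-(prop-1-en-2-yl)cyclohex-2-en-1-one | C1C[C@@H](C(C)=C)C(C)=C(Br)C1=O
F6 | step 11 | potassium dienolate of 21 (C7=C8 enolate, C11=C12 alkene) | C=C(C)C=1C[C@@H]2[C@](C)(CC[C@@H](OC(=O)/C(C)=C\C)[C@@]2(C)OC(C)=O)CC=1O[K]
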